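The retrosynthesis cuts, in this order: the aryl angelate C–O bond, the oxirane bonds C8–C9 and C9–O, the C10–OAc bond, the aryl C4–C8 bond and the benzylic isovalerate, ending at methyl 3-hydroxy-4-iodobenzoate.
Numbering: arene C1–C6 (C1 bears C7H2–O-isovalerate, C3 the angelate oxygen, C4 the side chain), C8 the quaternary oxirane carbon, C9 the oxirane CH2, C10 the CH2OAc carbon.
Enabling feature: the oxirane, the only ring besides the arene, ends the side chain; C8 is bonded only to arene carbon C4 and to C10, and C9 is a bare CH2, so C9 can be added as a methylene to a ketone at C8.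
Forward: silylate, reduce, isovaleroylate, join C4–C8 by iodine–magnesium exchange and acylation, introduce the acetate, close the oxirane by methylene transfer, then exchange the aryl silyl ether for the angelate in one flask.
Stereochemistry: C8 (R) comes from catalyst-controlled delivery of CH2 to the Re face of the ketone (O > CH2OAc > aryl); the Z double bond comes from angelic acid and is kept by acylations free of conjugate-adding nucleophiles.

Key step: step 7

Assumption: which antipode of the binaphthoxide ligand exposes the Re face of the aryl acetoxymethyl ketone is settled by one pilot run with each antipode; the route is written for the antipode that does.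

Step 1
Reactants: 1 methyl 3-hydroxy-4-iodobenzoate
Product: 2 methyl 3-(tert-butyldimethylsilyloxy)-4-iodobenzoate
Conditions: TBSCl, imidazole, DMF, rt
Reagents that add atoms: tert-butyldimethylsilyl chloride, CC(C)(C)[Si](C)(C)Cl
Why: Imidazole-promoted O-silylation of a phenol; the methyl ester and the aryl iodide are inert to it.

Step 2
Reactants: 2 methyl 3-(tert-butyldimethylsilyloxy)-4-iodobenzoate
Product: 3 [3-(tert-butyldimethylsilyloxy)-4-iodophenyl]methanol
Conditions: i-Bu2AlH (2.2 equiv), CH2Cl2, −78 to 0 °C; aq. KNaC4H4O6 (potassium sodium tartrate)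
Reagents that add atoms: none
Why: Hydride reduction of a benzoate ester to the benzylic alcohol; at low temperature this aluminium hydride touches neither the aryl iodide nor the aryl silyl ether.

Step 3
Reactants: 3 [3-(tert-butyldimethylsilyloxy)-4-iodophenyl]methanol
Product: 4 [3-(tert-butyldimethylsilyloxy)-4-iodophenyl]methyl 3-methylbutanoate
Conditions: 3-methylbutanoyl chloride, pyridine, DMAP (cat.), CH2Cl2, 0 °C to rt
Reagents that add atoms: 3-methylbutanoyl chloride, CC(C)CC(=O)Cl
Why: DMAP-catalysed acylation of an unhindered primary alcohol with an acid chloride, with no competing nucleophile in the molecule.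

Step 4
Reactants: 4 [3-(tert-butyldimethylsilyloxy)-4-iodophenyl]methyl 3-methylbutanoate; 5 2-chloro-N-methoxy-N-methylacetamide
Product: 7 [3-(tert-butyldimethylsilyloxy)-4-(2-chloroacetyl)phenyl]methyl 3-methylbutanoate, via arylmagnesium chloride 6 (not isolated)
Conditions: i-PrMgCl·LiCl (1.1 equiv), THF, −40 °C; then 5 (1.3 equiv), −40 to 0 °C; aq. NH4Cl
Reagents that add atoms: none
Why: Iodine–magnesium exchange is fast on an aryl iodide at a temperature where the aliphatic ester is not attacked, and the Weinreb ketone synthesis stops at the ketone because the chelated N-methoxy-N-methyl adduct holds until the quench; the carbon–magnesium bond is too covalent to trigger oxygen-to-carbon silyl migration.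

Step 5
Reactants: 7 [3-(tert-butyldimethylsilyloxy)-4-(2-chloroacetyl)phenyl]methyl 3-methylbutanoate
Product: 8 [4-(2-acetoxyacetyl)-3-(tert-butyldimethylsilyloxy)phenyl]methyl 3-methylbutanoate
Conditions: KOAc (1.5 equiv), NaI (10 mol%), acetone (dry), rt
Reagents that add atoms: potassium acetate, CC(=O)[O-].[K+]
Why: SN2 displacement at an α-halo ketone, helped by in situ Finkelstein exchange; the dry, near-neutral medium should spare the aryl silyl ether.

Step 6
Reactants: 9 trimethylsulfoxonium chloride
Product: 10 dimethyloxosulfonium methylide (titrated THF solution)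
Conditions: NaH (1.0 equiv, oil-free), THF, reflux; filtration under argon
Reagents that add atoms: none
Why: Deprotonation of the sulfoxonium salt by NaH is the standard generation of the Corey–Chaykovsky ylide; the chloride is chosen because NaCl is insoluble in THF and filters off, leaving a halide-free solution.

Step 7
Reactants: 8 [4-(2-acetoxyacetyl)-3-(tert-butyldimethylsilyloxy)phenyl]methyl 3-methylbutanoate; 10 dimethyloxosulfonium methylide
Product: 12 {4-[(2R)-2-(acetoxymethyl)oxiran-2-yl]-3-(tert-butyldimethylsilyloxy)phenyl}methyl 3-methylbutanoate, via sulfoxonium alkoxide betaine 11 (not isolated)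
Conditions: LaLi3(binaphthoxide)3 (single antipode, 5–10 mol%, from La(O-i-Pr)3, binaphthol and n-BuLi), (2,4,6-(MeO)3C6H2)3P=O (5–10 mol%), 5 Å molecular sieves, THF, rt; 10 (1.2 equiv) added over several hours by syringe pump; chromatography on Et3N-deactivated silica gel
Reagents that add atoms: none
Why: The trivalent lanthanum centre of the heterobimetallic complex, tuned by the phosphine oxide, acts as Lewis acid toward the ketone oxygen of 8 while one of its lithium aryloxide arms organises ylide 10, so the ylide carbon adds to the carbonyl carbon (C8–C9) to give betaine 11, whose alkoxide then expels dimethyl sulfoxide from C9 (C9–O). The closest known reaction type is the catalytic asymmetric Corey–Chaykovsky epoxidation of aryl methyl ketones with this same complex, here carried from a CH3 flank to a CH2OAc flank. The oxirane closes by 3-exo-tet displacement. The only new stereocentre, C8, is set by the binaphthoxide ligand, which has to present the Re face of the carbonyl (O > CH2OAc > aryl) to the ylide so that the oxirane is R. The step needs enantioface selectivity and ketone-over-ester chemoselectivity: the first rests on the size gap between the ortho-silyloxyaryl flank and the slim CH2OAc flank, helped by slow ylide addition that starves the uncatalysed pathway; the second rests on the low reactivity of the stabilised sulfoxonium ylide toward alkyl esters at room temperature and on the absence of any enoate at this stage.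

Step 8
Reactants: 13 angelic acid, (Z)-2-methylbut-2-enoic acid (two molecules per molecule of anhydride)
Product: 14 angelic anhydride, (Z)-2-methylbut-2-enoic anhydride
Conditions: 13 (2.0 equiv), N,N'-dicyclohexylcarbodiimide (1.0 equiv), CH2Cl2, 0 °C to rt; filtration; used without chromatography
Reagents that add atoms: angelic acid (the second molecule, which supplies the second acyl group), C/C=C(/C)C(=O)O
Why: Carbodiimide dehydration of two molecules of a carboxylic acid to the symmetrical anhydride: the O-acylisourea formed from the first molecule is taken by the carboxylate of the second, and with no nucleophilic catalyst present there is no reversible conjugate addition that could turn the Z acyl group into its E isomer.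

Step 9
Reactants: 12 {4-[(2R)-2-(acetoxymethyl)oxiran-2-yl]-3-(tert-butyldimethylsilyloxy)phenyl}methyl 3-methylbutanoate; 14 angelic anhydride
Product: 16 {4-[(2R)-2-(acetoxymethyl)oxiran-2-yl]-3-[(Z)-2-methylbut-2-enoyloxy]phenyl}methyl 3-methylbutanoate, via tetrabutylammonium phenoxide 15 (not isolated)
Conditions: 14 (2.5 equiv), Bu4NF (1.1 equiv, THF solution, added dropwise), THF, −20 to 0 °C; pH 7 buffer; chromatography on Et3N-deactivated silica gel
Reagents that add atoms: none
Why: Fluoride-triggered desilylative O-acylation (silyl-to-acyl exchange): fluoride cleaves the aryl O–Si bond and phenoxide 15 should be captured at once by the anhydride already in solution, before it can attack the neighbouring oxirane, while the absence of DMAP should keep the Z geometry and C8 is not involved.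

Compound list
1 | methyl 3-hydroxy-4-iodobenzoate | COC(=O)c1ccc(I)c(O)c1 | starting material
2 | methyl 3-(tert-butyldimethylsilyloxy)-4-iodobenzoate | COC(=O)c1ccc(I)c(O[Si](C)(C)C(C)(C)C)c1 | intermediate
3 | [3-(tert-butyldimethylsilyloxy)-4-iodophenyl]methanol | OCc1ccc(I)c(O[Si](C)(C)C(C)(C)C)c1 | intermediate
4 | [3-(tert-butyldimethylsilyloxy)-4-iodophenyl]methyl 3-methylbutanoate | CC(C)CC(=O)OCc1ccc(I)c(O[Si](C)(C)C(C)(C)C)c1 | intermediate
5 | 2-chloro-N-methoxy-N-methylacetamide | CON(C)C(=O)CCl | starting material
6 | {2-(tert-butyldimethylsilyloxy)-4-[(3-methylbutanoyloxy)methyl]phenyl}magnesium chloride (as its LiCl complex) | CC(C)CC(=O)OCc1ccc([Mg]Cl)c(O[Si](C)(C)C(C)(C)C)c1 | intermediate (not isolated)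
7 | [3-(tert-butyldimethylsilyloxy)-4-(2-chloroacetyl)phenyl]methyl 3-methylbutanoate | CC(C)CC(=O)OCc1ccc(C(=O)CCl)c(O[Si](C)(C)C(C)(C)C)c1 | intermediate
8 | [4-(2-acetoxyacetyl)-3-(tert-butyldimethylsilyloxy)phenyl]methyl 3-methylbutanoate | CC(C)CC(=O)OCc1ccc(C(=O)COC(C)=O)c(O[Si](C)(C)C(C)(C)C)c1 | intermediate
9 | trimethylsulfoxonium chloride | C[S+](C)(C)=O.[Cl-] | starting material
10 | dimethyloxosulfonium methylide | CS(C)(=C)=O | intermediate
11 | betaine from Re-face addition, {4-[(2S)-1-acetoxy-3-(dimethyloxosulfonio)-2-oxidopropan-2-yl]-3-(tert-butyldimethylsilyloxy)phenyl}methyl 3-methylbutanoate | CC(C)CC(=O)OCc1ccc([C@]([O-])(COC(C)=O)C[S+](C)(C)=O)c(O[Si](C)(C)C(C)(C)C)c1 | intermediate (not isolated)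
12 | {4-[(2R)-2-(acetoxymethyl)oxiran-2-yl]-3-(tert-butyldimethylsilyloxy)phenyl}methyl 3-methylbutanoate | CC(C)CC(=O)OCc1ccc([C@]2(COC(C)=O)CO2)c(O[Si](C)(C)C(C)(C)C)c1 | intermediate
13 | angelic acid, (Z)-2-methylbut-2-enoic acid | C/C=C(/C)C(=O)O | starting material
14 | angelic anhydride, (Z)-2-methylbut-2-enoic anhydride | C/C=C(/C)C(=O)OC(=O)C(/C)=C\C | intermediate
15 | tetrabutylammonium 2-[(2R)-2-(acetoxymethyl)oxiran-2-yl]-5-[(3-methylbutanoyloxy)methyl]phenolate | CC(C)CC(=O)OCc1ccc([C@]2(COC(C)=O)CO2)c([O-])c1.CCCC[N+](CCCC)(CCCC)CCCC | intermediate (not isolated)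
16 | {4-[(2R)-2-(acetoxymethyl)oxiran-2-yl]-3-[(Z)-2-methylbut-2-enoyloxy]phenyl}methyl 3-methylbutanoate | C/C=C(/C)C(=O)Oc1cc(COC(=O)CC(C)C)ccc1[C@]1(COC(C)=O)CO1 | target

Total step count: 9
Longest linear sequence: 7 steps (steps 1, 2, 3, 4, 5, 7, 9); steps 6 and 8 prepare the ylide and the anhydride.

Steps most likely to fail

Step 7. What may go wrong: poor discrimination of the two carbonyl faces, because the CH2OAc flank is bulkier than the methyl flank this catalyst is known to handle, the twisted ortho-substituted ketone may bind differently, and the activated ketone may react with free ylide. Base-induced enolisation toward C10, followed by acetyl migration, is a second risk. The fallback delivers the oxirane oxygen to an alkene instead and sets out from aryl iodide 4. Stille coupling with tributyl(prop-1-en-2-yl)stannane (Pd(PPh3)4, toluene, 100 °C) should give [3-(tert-butyldimethylsilyloxy)-4-(prop-1-en-2-yl)phenyl]methyl 3-methylbutanoate F1. Allylic oxidation (SeO2 cat., t-BuOOH, CH2Cl2, rt) should give [3-(tert-butyldimethylsilyloxy)-4-(3-hydroxyprop-1-en-2-yl)phenyl]methyl 3-methylbutanoate F2. Sharpless asymmetric epoxidation (Ti(O-i-Pr)4, L-(+)-diethyl tartrate, t-BuOOH, 4 Å molecular sieves, CH2Cl2, −20 °C) should give {3-(tert-butyldimethylsilyloxy)-4-[(2S)-2-(hydroxymethyl)oxiran-2-yl]phenyl}methyl 3-methylbutanoate F3. L-(+)-tartrate is chosen as the antipode that, by the usual rule, gives 2S epoxy alcohols from 2-substituted primary allylic alcohols; the descriptor is S only because CH2OH ranks below the ring CH2, and the spatial arrangement is that of 12. Acetylation (Ac2O, pyridine, 0 °C) comes back to the route at 12.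

Step 9. What may go wrong: the liberated phenoxide opens the neighbouring oxirane intramolecularly before it is acylated, or the acyl donor isomerises from Z to E. The fallback separates the two events and sets out from 12. Desilylation with Bu4NF buffered with AcOH (THF, 0 °C) releases only the neutral phenol, {4-[(2R)-2-(acetoxymethyl)oxiran-2-yl]-3-hydroxyphenyl}methyl 3-methylbutanoate F4, which is isolated quickly on deactivated silica gel. Acylation with anhydride 14 and Et3N (CH2Cl2, −20 °C, no DMAP) comes back to the route at 16.

Step 4. What may go wrong: the arylmagnesium species attacks the isovalerate of a second molecule, or acylation next to the ortho silyloxy group is sluggish. The fallback avoids any aryl–metal nucleophile and sets out from 4. Stille coupling with tributyl(1-ethoxyvinyl)stannane (Pd(PPh3)4, toluene, 100 °C) should give [3-(tert-butyldimethylsilyloxy)-4-(1-ethoxyvinyl)phenyl]methyl 3-methylbutanoate F5. Bromination of the enol ether in wet solvent (NBS, THF/H2O, 0 °C) should give [4-(2-bromoacetyl)-3-(tert-butyldimethylsilyloxy)phenyl]methyl 3-methylbutanoate F6. Displacement with KOAc in acetone comes back to the route at 8.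

Further compounds
F1 | step 7 | [3-(tert-butyldimethylsilyloxy)-4-(prop-1-en-2-yl)phenyl]methyl 3-methylbutanoate | CC(C)CC(=O)OCc1ccc(C(C)=C)c(O[Si](C)(C)C(C)(C)C)c1
F2 | step 7 | [3-(tert-butyldimethylsilyloxy)-4-(3-hydroxyprop-1-en-2-yl)phenyl]methyl 3-methylbutanoate | CC(C)CC(=O)OCc1ccc(C(=C)CO)c(O[Si](C)(C)C(C)(C)C)c1
F3 | step 7 | {3-(tert-butyldimethylsilyloxy)-4-[(2S)-2-(hydroxymethyl)oxiran-2-yl]phenyl}methyl 3-methylbutanoate | CC(C)CC(=O)OCc1ccc([C@]2(CO)CO2)c(O[Si](C)(C)C(C)(C)C)c1
F4 | step 9 | {4-[(2R)-2-(acetoxymethyl)oxiran-2-yl]-3-hydroxyphenyl}methyl 3-methylbutanoate | CC(C)CC(=O)OCc1ccc([C@]2(COC(C)=O)CO2)c(O)c1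
F5 | step 4 | [3-(tert-butyldimethylsilyloxy)-4-(1-ethoxyvinyl)phenyl]methyl 3-methylbutanoate | CCOC(=C)c1ccc(COC(=O)CC(C)C)cc1O[Si](C)(C)C(C)(C)C
F6 | step 4 | [4-(2-bromoacetyl)-3-(tert-butyldimethylsilyloxy)phenyl]methyl 3-methylbutanoate | CC(C)CC(=O)OCc1ccc(C(=O)CBr)c(O[Si](C)(C)C(C)(C)C)c1
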